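**Assumption:** methyl (R)-glycidate (sold; two steps from L-serine) is taken as the cheap chiral starting material. By CIP analysis the target is (S) at the side-chain carbon on indole C3 and (S) at the oxirane carbon.

## Retrosynthetic overview

- Target ⇒ 3,5-bis[(2R)-3-hydroxy-2-mesyloxy-3-methylbutyl]indole + palmitic acid. The C3 arm comes from a stereoinvertive 1,2-indolyl shift (a spirocyclopropane indolenine opened at CH2 by the acid); the C5 arm from oxirane closure with inversion.
- Bis-mesylate ⇒ tetraol ⇒ bis(α-hydroxy methyl ester), by four Grignard additions and sulfonylation of the two secondary alcohols.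
- Bis-ester ⇒ 3-alkylated 5-iodoindole + methyl (R)-glycidate; the C5–CH2 bond is made by a visible-light nickel/photoredox cross-electrophile coupling.
- That iodoindole ⇒ 5-iodoindole + methyl (R)-glycidate (Friedel–Crafts epoxide opening at indole C3).
- Ring order: indole bought; transient cyclopropane made and opened in the last step; oxirane last. Both stereocentres are C2 of the glycidate, each inverted once.

## Route

Step 1
Reactants: 1 5-iodo-1H-indole; 2 methyl (2R)-oxirane-2-carboxylate
Product: 3 methyl (2R)-2-hydroxy-3-(5-iodo-1H-indol-3-yl)propanoate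
Conditions: 1 (2 equiv, excess recovered), SnCl4 (1.2 equiv), CH2Cl2, −40 to 0 °C; aqueous NaHCO3
Reagents that add atoms: none
Why: SnCl4 activates the oxirane and the indole attacks through C3 at the unsubstituted CH2 carbon, away from the ester-bearing carbon (Friedel–Crafts alkylation by epoxide opening, the mode known for indoles with glycidic esters); C2 of 2 is not touched and stays (R).

Step 2
Reactants: 3 methyl (2R)-2-hydroxy-3-(5-iodo-1H-indol-3-yl)propanoate; 2 methyl (2R)-oxirane-2-carboxylate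
Product: 5 methyl (2R)-2-hydroxy-3-{3-[(2R)-2-hydroxy-3-methoxy-3-oxopropyl]-1H-indol-5-yl}propanoate, via iodohydrin 4 (not isolated)
Conditions: 2 (3 equiv), NiBr2(MeOCH2CH2OMe) (10 mol %), 4,4'-di-tert-butyl-2,2'-bipyridine (12 mol %), 2,4,5,6-tetra(9H-carbazol-9-yl)isophthalonitrile (2 mol %), Et3N·HI (0.5 equiv), Et3N (3 equiv), degassed N,N-dimethylacetamide, 450 nm LEDs, 25 °C
Reagents that add atoms: none
Why: Iodide opens 2 at CH2 to iodohydrin 4, whose primary alkyl radical is captured by the arylnickel species formed from 3 and coupled by reductive elimination while the excited photocatalyst, reduced by Et3N, turns the nickel over (nickel/photoredox cross-electrophile coupling of an aryl iodide with a terminal aliphatic epoxide, linear-selective through the iodohydrin); the carbinol centre is β to the radical carbon and stays (R).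

Step 3
Reactants: 5 methyl (2R)-2-hydroxy-3-{3-[(2R)-2-hydroxy-3-methoxy-3-oxopropyl]-1H-indol-5-yl}propanoate
Product: 6 (2R)-1-{3-[(2R)-2,3-dihydroxy-3-methylbutyl]-1H-indol-5-yl}-3-methylbutane-2,3-diol
Conditions: MeMgBr (10 equiv), THF, 0 to 25 °C; aqueous NH4Cl
Reagents that add atoms: methylmagnesium bromide, C[Mg]Br
Why: After NH and OH are deprotonated, each methyl ester takes up two methyl groups (Grignard addition to an ester); the α-alkoxide suppresses enolisation, so both (R) carbinol centres are kept and no new stereocentre forms.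

Step 4
Reactants: 6 (2R)-1-{3-[(2R)-2,3-dihydroxy-3-methylbutyl]-1H-indol-5-yl}-3-methylbutane-2,3-diol
Product: 7 (2R)-3-hydroxy-1-{3-[(2R)-3-hydroxy-2-(methanesulfonyloxy)-3-methylbutyl]-1H-indol-5-yl}-3-methylbutan-2-yl methanesulfonate
Conditions: MsCl (2.3 equiv), pyridine, CH2Cl2, −20 to 0 °C; cold work-up, used at once
Reagents that add atoms: methanesulfonyl chloride, CS(=O)(=O)Cl
Why: Chemoselective O-sulfonylation (mesylation), the secondary alcohols reacting far faster than the hindered tertiary alcohols or the indole NH, with retention at both (R) centres.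

Step 5
Reactants: 7 (2R)-3-hydroxy-1-{3-[(2R)-3-hydroxy-2-(methanesulfonyloxy)-3-methylbutyl]-1H-indol-5-yl}-3-methylbutan-2-yl methanesulfonate; 8 hexadecanoic acid
Product: 11 (2S)-2-(5-{[(2S)-3,3-dimethyloxiran-2-yl]methyl}-1H-indol-3-yl)-3-hydroxy-3-methylbutyl hexadecanoate, via spiroindolenine 9 (not isolated), via hydroxy mesylate ester 10 (not isolated)
Conditions: KN(SiMe3)2 (1.0 equiv), THF, −78 to 0 °C; then 8 (2.5 equiv), 0 to 25 °C; then 1,8-diazabicyclo[5.4.0]undec-7-ene (5 equiv), 25 to 40 °C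
Reagents that add atoms: none
Why: Proposed new method: one equivalent of base deprotonates only the indole NH (about ten pKa units more acidic than the tertiary alcohols), the indolide attacks the neighbouring mesylate carbon through C3 with inversion (3-exo-tet, Ar1-3 participation) to give spirocyclopropane indolenine 9, palmitic acid then protonates the imine nitrogen and its carboxylate opens the activated cyclopropane at the unhindered CH2 (the other ring carbon is neopentyl-like), which rearomatises the indole, leaves C3 bonded to the former carbinol carbon with net inversion and so sets the (S) side-chain centre while installing the ester, after which the amidine base closes the untouched C5 hydroxy mesylate to the (S)-oxirane with inversion (Williamson-type epoxide closure); the closest known reactions are the base-induced spirocyclisation of tryptophyl sulfonates and halides, phenonium-type 1,2-aryl shifts and the acid-promoted nucleophilic opening of spirocyclopropyl indolenines, none yet used to move an indole onto a stereogenic carbinol carbon with carboxylate capture.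

## Compound list

1 | 5-iodo-1H-indole | Ic1ccc2[nH]ccc2c1 | starting material
2 | methyl (2R)-oxirane-2-carboxylate | COC(=O)[C@H]1CO1 | starting material
3 | methyl (2R)-2-hydroxy-3-(5-iodo-1H-indol-3-yl)propanoate | COC(=O)[C@H](O)Cc1c[nH]c2ccc(I)cc12 | intermediate
4 | methyl (2S)-2-hydroxy-3-iodopropanoate (same spatial arrangement as 2; descriptor changes because CH2I outranks the ester carbon) | COC(=O)[C@H](O)CI | intermediate
5 | methyl (2R)-2-hydroxy-3-{3-[(2R)-2-hydroxy-3-methoxy-3-oxopropyl]-1H-indol-5-yl}propanoate | COC(=O)[C@H](O)Cc1c[nH]c2ccc(C[C@@H](O)C(=O)OC)cc12 | intermediate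
6 | (2R)-1-{3-[(2R)-2,3-dihydroxy-3-methylbutyl]-1H-indol-5-yl}-3-methylbutane-2,3-diol | CC(C)(O)[C@H](O)Cc1c[nH]c2ccc(C[C@@H](O)C(C)(C)O)cc12 | intermediate
7 | (2R)-3-hydroxy-1-{3-[(2R)-3-hydroxy-2-(methanesulfonyloxy)-3-methylbutyl]-1H-indol-5-yl}-3-methylbutan-2-yl methanesulfonate | CC(C)(O)[C@H](OS(C)(=O)=O)Cc1c[nH]c2ccc(C[C@@H](OS(C)(=O)=O)C(C)(C)O)cc12 | intermediate
8 | hexadecanoic acid (palmitic acid) | CCCCCCCCCCCCCCCC(=O)O | starting material
9 | (2R)-3-hydroxy-1-[(2R)-2-(2-hydroxypropan-2-yl)spiro[cyclopropane-1,3'-indol]-5'-yl]-3-methylbutan-2-yl methanesulfonate (both epimers at the spiro carbon; both give 10) | CC(C)(O)[C@@H]1CC12C=Nc3ccc(C[C@@H](OS(C)(=O)=O)C(C)(C)O)cc23 | intermediate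
10 | (2S)-3-hydroxy-2-{5-[(2R)-3-hydroxy-2-(methanesulfonyloxy)-3-methylbutyl]-1H-indol-3-yl}-3-methylbutyl hexadecanoate | CCCCCCCCCCCCCCCC(=O)OC[C@H](c1c[nH]c2ccc(C[C@@H](OS(C)(=O)=O)C(C)(C)O)cc12)C(C)(C)O | intermediate
11 | (2S)-2-(5-{[(2S)-3,3-dimethyloxiran-2-yl]methyl}-1H-indol-3-yl)-3-hydroxy-3-methylbutyl hexadecanoate | CCCCCCCCCCCCCCCC(=O)OC[C@H](c1c[nH]c2ccc(C[C@@H]3OC3(C)C)cc12)C(C)(C)O | target

## Step count and risks

Total step count: 5. Longest linear sequence: 5 (from 1; 2 is used twice).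

The three steps most likely to fail:

**Step 5, the new indolyl shift.** Opening of 9 at the substituted ring carbon, or oxirane formation on the C3 arm if more than one equivalent of base is present, would defeat it. The fallback uses known chemistry, sets out from 1 and comes back at 10. Bought [(2R)-3,3-dimethyloxiran-2-yl]methanol F1 is silylated (t-BuMe2SiCl, imidazole) to tert-butyl{[(2R)-3,3-dimethyloxiran-2-yl]methoxy}dimethylsilane F2. Compound 1 is converted with EtMgBr into (5-iodo-1H-indol-1-yl)magnesium bromide F3, which opens F2 through C3 at the secondary oxirane carbon with inversion (the known C3-alkylation of indolylmagnesium halides by epoxides) to give (3S)-4-{[tert-butyl(dimethyl)silyl]oxy}-3-(5-iodo-1H-indol-3-yl)-2-methylbutan-2-ol F4. The step-2 coupling of F4 with 2 gives methyl (2R)-3-{3-[(2S)-1-{[tert-butyl(dimethyl)silyl]oxy}-3-hydroxy-3-methylbutan-2-yl]-1H-indol-5-yl}-2-hydroxypropanoate F5. MeMgBr gives (2R)-1-{3-[(2S)-1-{[tert-butyl(dimethyl)silyl]oxy}-3-hydroxy-3-methylbutan-2-yl]-1H-indol-5-yl}-3-methylbutane-2,3-diol F6, and Bu4NF gives (2S)-2-{5-[(2R)-2,3-dihydroxy-3-methylbutyl]-1H-indol-3-yl}-3-methylbutane-1,3-diol F7. One equivalent of hexadecanoyl chloride with 2,4,6-collidine at −40 °C acylates the only primary alcohol to give (2S)-2-{5-[(2R)-2,3-dihydroxy-3-methylbutyl]-1H-indol-3-yl}-3-hydroxy-3-methylbutyl hexadecanoate F8. MsCl in pyridine then sulfonylates the one secondary alcohol to give 10, which the amidine base closes to 11 as in the last stage of step 5.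

**Step 2, the photochemical coupling.** Base-induced loss of HI from iodohydrin 4 to methyl pyruvate, or protodeiodination of 3, would erode it. The fallback sets out from 1 and comes back at 5. It replaces the radical coupling by a two-electron epoxide opening with an arylcopper and reverses the order of the two alkylations. Compound 1 is N-silylated (NaH, i-Pr3SiCl) to 5-iodo-1-[tri(propan-2-yl)silyl]-1H-indole F9. Iodine–magnesium exchange (i-PrMgCl·LiCl) gives {1-[tri(propan-2-yl)silyl]-1H-indol-5-yl}magnesium chloride F10. CuI-catalysed opening of 2 at CH2 (THF, −40 °C) gives methyl (2R)-2-hydroxy-3-{1-[tri(propan-2-yl)silyl]-1H-indol-5-yl}propanoate F11, and Bu4NF gives methyl (2R)-2-hydroxy-3-(1H-indol-5-yl)propanoate F12. The SnCl4 alkylation of step 1, with a second molecule of 2 at C3 of F12, gives 5.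

**Step 1, the Friedel–Crafts opening.** Chloride opening of 2 and indole oligomerisation compete. The fallback sets out from 1 and comes back at 5; it joins the C3 arm by cross-coupling instead of Friedel–Crafts chemistry, and so shares the step-2 risk. Iodination of 1 (I2, KOH, DMF) gives 3,5-diiodo-1H-indole F13, and di-tert-butyl dicarbonate with 4-(dimethylamino)pyridine gives tert-butyl 3,5-diiodo-1H-indole-1-carboxylate F14. A twofold photochemical nickel coupling with 2 under the step-2 conditions gives tert-butyl 3,5-bis[(2R)-2-hydroxy-3-methoxy-3-oxopropyl]-1H-indole-1-carboxylate F15, and K2CO3 in MeOH removes the carbamate to give 5.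

## Further compounds

F1 | step 5 | [(2R)-3,3-dimethyloxiran-2-yl]methanol | OC[C@H]1OC1(C)C
F2 | step 5 | tert-butyl{[(2R)-3,3-dimethyloxiran-2-yl]methoxy}dimethylsilane | CC(C)(C)[Si](C)(C)OC[C@H]1OC1(C)C
F3 | step 5 | (5-iodo-1H-indol-1-yl)magnesium bromide | Br[Mg]n1ccc2cc(I)ccc21
F4 | step 5 | (3S)-4-{[tert-butyl(dimethyl)silyl]oxy}-3-(5-iodo-1H-indol-3-yl)-2-methylbutan-2-ol | CC(C)(C)[Si](C)(C)OC[C@H](c1c[nH]c2ccc(I)cc12)C(C)(C)O
F5 | step 5 | methyl (2R)-3-{3-[(2S)-1-{[tert-butyl(dimethyl)silyl]oxy}-3-hydroxy-3-methylbutan-2-yl]-1H-indol-5-yl}-2-hydroxypropanoate | CC(C)(C)[Si](C)(C)OC[C@H](c1c[nH]c2ccc(C[C@@H](O)C(=O)OC)cc12)C(C)(C)O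
F6 | step 5 | (2R)-1-{3-[(2S)-1-{[tert-butyl(dimethyl)silyl]oxy}-3-hydroxy-3-methylbutan-2-yl]-1H-indol-5-yl}-3-methylbutane-2,3-diol | CC(C)(C)[Si](C)(C)OC[C@H](c1c[nH]c2ccc(C[C@@H](O)C(C)(C)O)cc12)C(C)(C)O
F7 | step 5 | (2S)-2-{5-[(2R)-2,3-dihydroxy-3-methylbutyl]-1H-indol-3-yl}-3-methylbutane-1,3-diol | OC[C@H](c1c[nH]c2ccc(C[C@@H](O)C(C)(C)O)cc12)C(C)(C)O
F8 | step 5 | (2S)-2-{5-[(2R)-2,3-dihydroxy-3-methylbutyl]-1H-indol-3-yl}-3-hydroxy-3-methylbutyl hexadecanoate | CCCCCCCCCCCCCCCC(=O)OC[C@H](c1c[nH]c2ccc(C[C@@H](O)C(C)(C)O)cc12)C(C)(C)O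
F9 | step 2 | 5-iodo-1-[tri(propan-2-yl)silyl]-1H-indole | CC(C)[Si](C(C)C)(C(C)C)n1ccc2cc(I)ccc21
F10 | step 2 | {1-[tri(propan-2-yl)silyl]-1H-indol-5-yl}magnesium chloride | CC(C)[Si](C(C)C)(C(C)C)n1ccc2cc([Mg]Cl)ccc21
F11 | step 2 | methyl (2R)-2-hydroxy-3-{1-[tri(propan-2-yl)silyl]-1H-indol-5-yl}propanoate | COC(=O)[C@H](O)Cc1ccc2c(c1)ccn2[Si](C(C)C)(C(C)C)C(C)C
F12 | step 2 | methyl (2R)-2-hydroxy-3-(1H-indol-5-yl)propanoate | COC(=O)[C@H](O)Cc1ccc2[nH]ccc2c1
F13 | step 1 | 3,5-diiodo-1H-indole | Ic1c[nH]c2ccc(I)cc12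
F14 | step 1 | tert-butyl 3,5-diiodo-1H-indole-1-carboxylate | CC(C)(C)OC(=O)n1cc(I)c2cc(I)ccc21
F15 | step 1 | tert-butyl 3,5-bis[(2R)-2-hydroxy-3-methoxy-3-oxopropyl]-1H-indole-1-carboxylate | COC(=O)[C@H](O)Cc1cn(C(=O)OC(C)(C)C)c2ccc(C[C@@H](O)C(=O)OC)cc12
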